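Atoms of the lower flavan unit carry primes. Everything rests on cutting the C4'–C4a' bond of the lower pyran ring, which is closed last by a 6-endo Friedel–Crafts epoxy–arene cyclization. The step exploits lower ring A: C4a' is ortho to the ether oxygen O1' and para to the free C7' hydroxyl, within six-membered reach of the terminal oxirane carbon C4'. In one operation it completes the skeleton and delivers the 2',3'-cis flavan-3-ol, because C2' and C3' are already set in a threo aryl glycidyl-type ether. The precursor is a benzylated fisetinidol whose C4 carries, 3,4-cis through a boron-delivered arylation, a 2-hydroxy-4-aryloxyphenyl group bearing the aryl(oxiranyl)methyl arm.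

Key step: step 8

Assumption: (2R,3R)-fustin (natural dihydrofisetin) is bought as the single enantiomer.

Step 1
Reactants: 1 (2R,3R)-fustin
Product: 2 (2R,3R)-7-(benzyloxy)-2-[3,4-bis(benzyloxy)phenyl]-3-hydroxychroman-4-one
Conditions: BnBr, K2CO3, DMF, rt, N2
Reagents that add atoms: benzyl bromide, BrCc1ccccc1
Why: Williamson etherification with a weak base should alkylate only the three phenols and leave the C3 alcohol and both stereocenters untouched.

Step 2
Reactants: 2 (2R,3R)-7-(benzyloxy)-2-[3,4-bis(benzyloxy)phenyl]-3-hydroxychroman-4-one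
Product: 3 (2R,3S,4R)-7-(benzyloxy)-2-[3,4-bis(benzyloxy)phenyl]chromane-3,4-diol
Conditions: NaBH4, THF/MeOH, 0 °C
Reagents that add atoms: none
Why: Borohydride reduction of a dihydroflavonol by axial hydride delivery should give the equatorial C4 hydroxyl trans to the C3 hydroxyl (4R), and either C4 epimer would converge on the same epoxide in step 3.

Step 3
Reactants: 3 (2R,3S,4R)-7-(benzyloxy)-2-[3,4-bis(benzyloxy)phenyl]chromane-3,4-diol
Product: 4 (2R,3S,4S)-7-(benzyloxy)-2-[3,4-bis(benzyloxy)phenyl]-3,4-epoxychromane (oxirane oxygen anti to the 2-aryl group)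
Conditions: PPh3, DIAD, THF, 0 °C to rt; filtration through basic alumina, used at once
Reagents that add atoms: none
Why: Mitsunobu cyclodehydration of a trans-1,2-diol, in which the benzylic C4 oxyphosphonium is displaced by the C3 oxygen, so the oxirane must lie on the face of O3, anti to the 2-aryl group.

Step 4
Reactants: 5 3,4-bis(benzyloxy)benzaldehyde; 6 vinylmagnesium bromide
Product: 7 rac-1-[3,4-bis(benzyloxy)phenyl]prop-2-en-1-ol
Conditions: THF, −78 °C to 0 °C; then H2O
Reagents that add atoms: none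
Why: Grignard addition to an aryl aldehyde should give the racemic allylic alcohol, which is resolved in step 5.

Step 5
Reactants: 7 rac-1-[3,4-bis(benzyloxy)phenyl]prop-2-en-1-ol
Product: 8 (R)-[3,4-bis(benzyloxy)phenyl][(S)-oxiran-2-yl]methanol (erythro)
Conditions: Ti(OiPr)4 (cat.), D-(−)-DIPT (cat.), t-BuOOH (0.6 equiv), 4 Å MS, CH2Cl2, −20 °C
Reagents that add atoms: tert-butyl hydroperoxide, CC(C)(C)OO
Why: Sharpless asymmetric epoxidation run as a kinetic resolution, in which the D-tartrate catalyst should epoxidise the S alcohol fast and erythro-selectively on the face it dictates, setting the oxirane carbon as S, while the R enantiomer of 7 is left unreacted and removed by chromatography.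

Step 6
Reactants: 8 (R)-[3,4-bis(benzyloxy)phenyl][(S)-oxiran-2-yl]methanol; 9 resorcinol
Product: 10 3-{(S)-[3,4-bis(benzyloxy)phenyl][(S)-oxiran-2-yl]methoxy}phenol (threo)
Conditions: resorcinol (5 equiv), PPh3, DIAD, THF, 0 °C to rt
Reagents that add atoms: none
Why: Mitsunobu etherification should proceed by SN2 inversion at the benzylic carbinol (R to S), the adjacent oxirane disfavouring ionisation and the excess of resorcinol limiting the reaction to the mono-ether, so that the erythro epoxy alcohol becomes the threo aryl ether.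

Step 7
Reactants: 10 3-{(S)-[3,4-bis(benzyloxy)phenyl][(S)-oxiran-2-yl]methoxy}phenol; 4 (2R,3S,4S)-7-(benzyloxy)-2-[3,4-bis(benzyloxy)phenyl]-3,4-epoxychromane
Product: 12 (2R,3S,4S)-7-(benzyloxy)-2-[3,4-bis(benzyloxy)phenyl]-4-[4-{(S)-[3,4-bis(benzyloxy)phenyl][(S)-oxiran-2-yl]methoxy}-2-hydroxyphenyl]chroman-3-ol, via triaryl borate 11 (not isolated)
Conditions: 10 (3 equiv), BH3·SMe2 (1 equiv), CH2Cl2, 0 °C to rt; then 4 (1 equiv), toluene, −78 °C to 0 °C; then H2O
Reagents that add atoms: none
Why: This is the known syn-selective Friedel–Crafts-type opening of a benzylic epoxide by an electron-rich aryl borate, in which boron binds the oxirane oxygen, the benzylic C4–O bond ionises and an aryloxy ligand delivers its free ortho carbon (para to the ether oxygen) to C4 from the same face, which should set C4 as S with the new aryl group cis to the C3 hydroxyl.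

Step 8
Reactants: 12 (2R,3S,4S)-7-(benzyloxy)-2-[3,4-bis(benzyloxy)phenyl]-4-[4-{(S)-[3,4-bis(benzyloxy)phenyl][(S)-oxiran-2-yl]methoxy}-2-hydroxyphenyl]chroman-3-ol
Product: 13 (2R,3S,4S)-7-(benzyloxy)-2-[3,4-bis(benzyloxy)phenyl]-4-{(2S,3S)-2-[3,4-bis(benzyloxy)phenyl]-3,7-dihydroxychroman-6-yl}chroman-3-ol
Conditions: AuCl3 (5 mol %), AgOTf (15 mol %), ClCH2CH2Cl, 0 °C to rt
Reagents that add atoms: none
Why: The cationic trivalent gold Lewis acid should bind the oxirane oxygen, and lower ring A then attacks the terminal carbon C4' with C4a' in an SN2-like Friedel–Crafts step, after which proton loss from the arenium ion restores the phenol and frees the C3' hydroxyl. The closest known reaction type is the metal-catalysed intramolecular epoxy–arene cyclization of aryl glycidyl ethers to chroman-3-ols. The pyran ring closes in the 6-endo-tet mode through the C4'–C4a' bond. No stereocenter is formed: C3' keeps its configuration because the bond is made at the CH2 terminus and C2' is untouched, so the threo ether (erythro epoxy alcohol of step 5, inverted in step 6) is delivered as the (2'S,3'S) 2',3'-cis flavan-3-ol. The step needs attack at C4a' and not at C8', and 6-endo and not 5-exo opening, which the para hydroxyl at C7', the crowding of C8' between two oxygens and the hindered internal oxirane carbon C3' should secure. It also needs the benzylic aryl ether at C2' to resist ionisation, which the electron-withdrawing oxirane next to it and the low catalyst loading favour.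

Step 9
Reactants: 13 (2R,3S,4S)-7-(benzyloxy)-2-[3,4-bis(benzyloxy)phenyl]-4-{(2S,3S)-2-[3,4-bis(benzyloxy)phenyl]-3,7-dihydroxychroman-6-yl}chroman-3-ol
Product: 14 (2R,3S,4S)-2-(3,4-dihydroxyphenyl)-4-[(2S,3S)-2-(3,4-dihydroxyphenyl)-3,7-dihydroxychroman-6-yl]chromane-3,7-diol (CNP0187520.5)
Conditions: H2 (1 atm), Pd(OH)2/C, THF/MeOH, rt
Reagents that add atoms: none
Why: Catalytic hydrogenolysis should remove the five benzyl ethers under conditions in which the cyclic benzylic C2–O1 ether bonds of flavans are known to survive, and no stereocenter is touched.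

Compound list
1 | (2R,3R)-fustin, (2R,3R)-2-(3,4-dihydroxyphenyl)-3,7-dihydroxychroman-4-one | Oc1ccc2c(c1)O[C@H](c1ccc(O)c(O)c1)[C@@H](O)C2=O | starting material
2 | (2R,3R)-7-(benzyloxy)-2-[3,4-bis(benzyloxy)phenyl]-3-hydroxychroman-4-one | c1ccccc1COc1ccc2c(c1)O[C@H](c1ccc(OCc3ccccc3)c(OCc3ccccc3)c1)[C@@H](O)C2=O | intermediate
3 | (2R,3S,4R)-7-(benzyloxy)-2-[3,4-bis(benzyloxy)phenyl]chromane-3,4-diol | c1ccccc1COc1ccc2c(c1)O[C@H](c1ccc(OCc3ccccc3)c(OCc3ccccc3)c1)[C@@H](O)[C@@H]2O | intermediate
4 | (2R,3S,4S)-7-(benzyloxy)-2-[3,4-bis(benzyloxy)phenyl]-3,4-epoxychromane, oxirane anti to the 2-aryl group | c1ccccc1COc1ccc2c(c1)O[C@H](c1ccc(OCc3ccccc3)c(OCc3ccccc3)c1)[C@H]4O[C@@H]24 | intermediate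
5 | 3,4-bis(benzyloxy)benzaldehyde | O=Cc1ccc(OCc2ccccc2)c(OCc2ccccc2)c1 | starting material
6 | vinylmagnesium bromide | C=C[Mg]Br | starting material
7 | rac-1-[3,4-bis(benzyloxy)phenyl]prop-2-en-1-ol | C=CC(O)c1ccc(OCc2ccccc2)c(OCc2ccccc2)c1 | intermediate
8 | (R)-[3,4-bis(benzyloxy)phenyl][(S)-oxiran-2-yl]methanol | O[C@H](c1ccc(OCc2ccccc2)c(OCc2ccccc2)c1)[C@@H]1CO1 | intermediate
9 | resorcinol | Oc1cccc(O)c1 | starting material
10 | 3-{(S)-[3,4-bis(benzyloxy)phenyl][(S)-oxiran-2-yl]methoxy}phenol | Oc1cccc(O[C@@H](c2ccc(OCc3ccccc3)c(OCc3ccccc3)c2)[C@@H]2CO2)c1 | intermediate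
11 | tris[3-{(S)-[3,4-bis(benzyloxy)phenyl][(S)-oxiran-2-yl]methoxy}phenyl] borate | B(Oc1cccc(O[C@@H](c2ccc(OCc3ccccc3)c(OCc3ccccc3)c2)[C@@H]2CO2)c1)(Oc1cccc(O[C@@H](c2ccc(OCc3ccccc3)c(OCc3ccccc3)c2)[C@@H]2CO2)c1)Oc1cccc(O[C@@H](c2ccc(OCc3ccccc3)c(OCc3ccccc3)c2)[C@@H]2CO2)c1 | intermediate
12 | (2R,3S,4S)-7-(benzyloxy)-2-[3,4-bis(benzyloxy)phenyl]-4-[4-{(S)-[3,4-bis(benzyloxy)phenyl][(S)-oxiran-2-yl]methoxy}-2-hydroxyphenyl]chroman-3-ol | c1ccccc1COc1ccc2c(c1)O[C@H](c1ccc(OCc3ccccc3)c(OCc3ccccc3)c1)[C@@H](O)[C@H]2c1ccc(O[C@@H](c3ccc(OCc4ccccc4)c(OCc4ccccc4)c3)[C@@H]3CO3)cc1O | intermediate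
13 | (2R,3S,4S)-7-(benzyloxy)-2-[3,4-bis(benzyloxy)phenyl]-4-{(2S,3S)-2-[3,4-bis(benzyloxy)phenyl]-3,7-dihydroxychroman-6-yl}chroman-3-ol | c1ccccc1COc1ccc2c(c1)O[C@H](c1ccc(OCc3ccccc3)c(OCc3ccccc3)c1)[C@@H](O)[C@H]2c1cc2c(cc1O)O[C@@H](c1ccc(OCc3ccccc3)c(OCc3ccccc3)c1)[C@@H](O)C2 | intermediate
14 | (2R,3S,4S)-2-(3,4-dihydroxyphenyl)-4-[(2S,3S)-2-(3,4-dihydroxyphenyl)-3,7-dihydroxychroman-6-yl]chromane-3,7-diol | Oc1ccc2c(c1)O[C@H](c1ccc(O)c(O)c1)[C@@H](O)[C@H]2c1cc2c(cc1O)O[C@@H](c1ccc(O)c(O)c1)[C@@H](O)C2 | target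

Total step count: 9. Longest linear sequence: 6 steps (steps 1, 2, 3, 7, 8, 9, or equally steps 4, 5, 6, 7, 8, 9).

Steps most likely to fail

Step 7. The boron-bound ion pair may transfer the aryloxy oxygen instead of the ortho carbon, or the strongly stabilised C4 cation may escape the ion pair so that facial control is lost. The oxirane of 10 may also be reduced while the borate is formed. The fallback sets out from diol 3, so it bypasses the labile epoxide 4 as well, and comes back at 12. Friedel–Crafts condensation of the benzylic C4 cation of 3 with excess resorcinol 9 (BF3·OEt2 cat., dioxane) should give both C4 epimers of the adduct. The 3,4-cis epimer (2R,3S,4S)-7-(benzyloxy)-2-[3,4-bis(benzyloxy)phenyl]-4-(2,4-dihydroxyphenyl)chroman-3-ol F1 is separated by chromatography. It is then etherified with epoxy alcohol 8 under Mitsunobu conditions (PPh3, DIAD, THF) at the unhindered hydroxyl para to the flavanyl group, which gives 12.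

Step 8. The Lewis acid may ionise the benzylic aryl ether at C2', causing cleavage or epimerisation, or the arene may attack through C8' or open the oxirane in the 5-exo sense. The fallback sets out from 12 and comes back at 13. Bromination with NBS (CH2Cl2, −78 °C) para to the free C7' hydroxyl should give (2R,3S,4S)-7-(benzyloxy)-2-[3,4-bis(benzyloxy)phenyl]-4-[4-{(S)-[3,4-bis(benzyloxy)phenyl][(S)-oxiran-2-yl]methoxy}-5-bromo-2-hydroxyphenyl]chroman-3-ol F2. A nickel-catalysed reductive cross-electrophile coupling of the aryl bromide with the oxirane (NiBr2·glyme, 2,2'-bipyridine, NaI, Et3N·HCl, Zn, DMPU, rt) then forms the same C4'–C4a' bond without acid. Iodide opens the oxirane at the terminal carbon before the C–C coupling, and the bromide fixes the site of ring closure.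

Step 1. The base may open ring C of the dihydroflavonol through its enolate, with loss of the C2 and C3 configuration, and air may oxidise it to the flavonol. The fallback sets out from 1 and comes back at 3. Unprotected fustin is reduced first (NaBH4, MeOH, 0 °C) to (2R,3S,4R)-2-(3,4-dihydroxyphenyl)chromane-3,4,7-triol F3, which removes the enolisable ketone before any base is used. Benzylation of its three phenols (BnBr, K2CO3, DMF, rt) then gives 3.

Further compounds
F1 | step 7 | (2R,3S,4S)-7-(benzyloxy)-2-[3,4-bis(benzyloxy)phenyl]-4-(2,4-dihydroxyphenyl)chroman-3-ol | c1ccccc1COc1ccc2c(c1)O[C@H](c1ccc(OCc3ccccc3)c(OCc3ccccc3)c1)[C@@H](O)[C@H]2c1ccc(O)cc1O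
F2 | step 8 | (2R,3S,4S)-7-(benzyloxy)-2-[3,4-bis(benzyloxy)phenyl]-4-[4-{(S)-[3,4-bis(benzyloxy)phenyl][(S)-oxiran-2-yl]methoxy}-5-bromo-2-hydroxyphenyl]chroman-3-ol | c1ccccc1COc1ccc2c(c1)O[C@H](c1ccc(OCc3ccccc3)c(OCc3ccccc3)c1)[C@@H](O)[C@H]2c1cc(Br)c(O[C@@H](c3ccc(OCc4ccccc4)c(OCc4ccccc4)c3)[C@@H]3CO3)cc1O
F3 | step 1 | (2R,3S,4R)-2-(3,4-dihydroxyphenyl)chromane-3,4,7-triol | Oc1ccc2c(c1)O[C@H](c1ccc(O)c(O)c1)[C@@H](O)[C@@H]2O
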